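**Retrosynthetic overview**
1. Target 30 ⇐ 1(10)-olefin 29 by a last-step Schenck ene reaction (C1–OOH bond, Δ10(14)); 29 ⇐ alcohol 21 + side-chain acid 26 (ester C–O, then acetonide removal).
2. 21 ⇐ bromo-enal 18 by indium Barbier macrocyclisation: the ten-membered carbocycle (C6–C7) forms first and the cis-fused γ-lactone (O6–C12) closes in the same operation; these are the only two rings.
3. 18 ⇐ diene 15: a palladium-catalysed 1,4-hydroxy-acetoxylation of the 2-substituted butadiene makes the C6–O and C15–O bonds and fixes the C4=C5 geometry (new step), followed by oxidation to the enal and SN2' bromination.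
4. 15 ⇐ isoprene + allylic bromide 8 (allyl–allyl coupling), Swern oxidation of a primary silyl ether, vinylalumination with methyl propiolate.
5. 8 ⇐ (R)-glycidol (C8 stereocentre) + acetylide, then Zr-catalysed carboalumination/formaldehyde (E-C1=C10); 26 ⇐ malate-derived dioxolane acetate 22.

Assumption: locants C1–C15 are germacrane locants of the target (C1 = CH–OOH, C6 = lactone O–CH, C8 = ester O–CH, C12 = lactone C=O, C14 = 10-methyl/methylidene, C15 = CH2OAc) and serve only to describe compounds; all starting materials listed are taken as purchasable.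

**Route**

Step 1
Reactants: 1 (R)-glycidol; 2 lithium acetylide–ethylenediamine complex (LiC≡CH·H2NCH2CH2NH2)
Product: 3 (S)-pent-4-yne-1,2-diol
Conditions: 2 (2.5 equiv), DMSO, 0 → 25 °C; H2O work-up
Reagents that add atoms: none
Why: Acetylide opens the epoxide by SN2 at the terminal CH2 (the Payne rearrangement of the glycidol alkoxide is degenerate), so the stereocentre is untouched and becomes C8 of the target.

Step 2
Reactants: 3 (S)-pent-4-yne-1,2-diol
Product: 4 (S)-4,5-bis(triethylsilyloxy)pent-1-yne
Conditions: Et3SiCl (2.4 equiv), imidazole, DMF, 0 → 25 °C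
Reagents that add atoms: chlorotriethylsilane, CC[Si](CC)(CC)Cl
Why: Standard silylation; triethylsilyl is chosen because the primary ether is later converted directly into the aldehyde while the secondary one survives until step 11.

Step 3
Reactants: 4 (S)-4,5-bis(triethylsilyloxy)pent-1-yne
Product: 6 (S,E)-3-methyl-5,6-bis(triethylsilyloxy)hex-2-en-1-ol, via alkenylalane 5 (not isolated)
Conditions: AlMe3 (2.5 equiv), Cp2ZrCl2 (20 mol %), CH2Cl2, 0 → 25 °C; n-BuLi, THF, −78 °C; (CH2O)n, −78 → 25 °C; H2O work-up
Reagents that add atoms: trimethylaluminium, C[Al](C)C; paraformaldehyde (formaldehyde), C=O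
Why: Negishi zirconium-catalysed syn-carboalumination puts the methyl group (C14) on the internal carbon and aluminium on the terminus, and the derived alanate is hydroxymethylated with retention, giving the E-trisubstituted C1=C10 olefin.

Step 4
Reactants: 6 (S,E)-3-methyl-5,6-bis(triethylsilyloxy)hex-2-en-1-ol
Product: 8 (S,E)-1-bromo-3-methyl-5,6-bis(triethylsilyloxy)hex-2-ene, via allylic mesylate 7 (not isolated)
Conditions: MsCl, Et3N, CH2Cl2, −40 °C; then LiBr, THF, 0 °C
Reagents that add atoms: lithium bromide, [Li+].[Br-]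
Why: Mesylation and SN2 displacement by bromide at the primary allylic carbon proceed under non-acidic conditions that keep both silyl ethers and the olefin geometry.

Step 5
Reactants: 8 (S,E)-1-bromo-3-methyl-5,6-bis(triethylsilyloxy)hex-2-ene; 9 isoprene
Product: 11 (S,E)-4-methyl-8-methylidene-1,2-bis(triethylsilyloxy)deca-4,9-diene, via potassium isoprenide 10 (not isolated)
Conditions: 9 (5 equiv), 2,2,6,6-tetramethylpiperidine, n-BuLi, KOt-Bu, THF, −78 → −50 °C; then 8, −78 → −20 °C
Reagents that add atoms: none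
Why: Allyl–allyl coupling: metalated isoprene is a symmetrical 2-vinylallyl anion (both CH2 termini equivalent) and attacks the primary allylic bromide by SN2 to give the 2-substituted butadiene with C2–C3 in place.

Step 6
Reactants: 11 (S,E)-4-methyl-8-methylidene-1,2-bis(triethylsilyloxy)deca-4,9-diene
Product: 12 (S,E)-4-methyl-8-methylidene-2-(triethylsilyloxy)deca-4,9-dienal
Conditions: (COCl)2 (4 equiv), DMSO, CH2Cl2, −78 → −40 °C; i-Pr2NEt-free quench with Et3N, −78 → 0 °C
Reagents that add atoms: none
Why: Under Swern conditions a primary triethylsilyl ether is transferred to the chlorosulfonium salt and oxidised directly to the aldehyde while the secondary silyl ether and the diene are inert; low temperature limits α-epimerisation.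

Step 7
Reactants: 12 (S,E)-4-methyl-8-methylidene-2-(triethylsilyloxy)deca-4,9-dienal; 13 methyl propiolate
Product: 15 methyl (4S,6E)-3-hydroxy-6-methyl-2,10-dimethylidene-4-(triethylsilyloxy)dodeca-6,11-dienoate (C3 epimers), via vinylalane 14 (not isolated)
Conditions: i-Bu2AlH, N-methylmorpholine N-oxide, THF, 0 °C; 13; then 12, 0 → 25 °C; H2O work-up
Reagents that add atoms: none
Why: Vinylalumination (a base-free Morita–Baylis–Hillman equivalent): the α-aluminated acrylate adds 1,2 to the aldehyde without the amine that would epimerise the α-silyloxy aldehyde; the new carbinol centre is destroyed in step 9.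

Step 8
Reactants: 15 methyl (4S,6E)-3-hydroxy-6-methyl-2,10-dimethylidene-4-(triethylsilyloxy)dodeca-6,11-dienoate
Product: 17 methyl (4S,6E,10E)-10-(acetoxymethyl)-3-hydroxy-6-methyl-2-methylidene-12-oxo-4-(triethylsilyloxy)dodeca-6,10-dienoate, via hydroxy acetate 16 (not isolated)
Conditions: Pd(OAc)2 (5 mol %), p-benzoquinone (1.2 equiv), LiOAc (2 equiv), AcOH (2 equiv), acetone–H2O 4:1, 20 °C, dark; then TEMPO (10 mol %), PhI(OAc)2 (2.5 equiv), same flask, 0 → 20 °C
Reagents that add atoms: water, O; acetic acid (LiOAc/AcOH buffer), CC(=O)O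
Why: Proposed new method: an unsymmetrical Pd(OAc)2/benzoquinone-catalysed 1,4-dioxygenation in which bulk water adds by external anti attack to the unhindered vinyl terminus C6 of the diene complex of divalent palladium to give a 2-alkyl-4-hydroxy-π-allylpalladium, after which palladium-bound acetate is delivered (benzoquinone-induced) to the unsubstituted terminus C15; the syn arrangement of the CH2OH arm and the C3 chain on the allyl gives the C4=C5 olefin with C3/C6 cis, and TEMPO/PhI(OAc)2 then oxidises only the primary allylic alcohol without Z/E isomerisation; closest known reaction types are the Bäckvall 1,4-diacetoxylation, 1,4-oxylactonisation and alkoxy-acyloxylation of 1,3-dienes and the Wacker hydroxypalladation of butadiene.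

Step 9
Reactants: 17 methyl (4S,6E,10E)-10-(acetoxymethyl)-3-hydroxy-6-methyl-2-methylidene-12-oxo-4-(triethylsilyloxy)dodeca-6,10-dienoate
Product: 18 methyl (2Z,4S,6E,10E)-10-(acetoxymethyl)-2-(bromomethyl)-6-methyl-12-oxo-4-(triethylsilyloxy)dodeca-2,6,10-trienoate
Conditions: NBS, Me2S, CH2Cl2, −20 → 0 °C
Reagents that add atoms: N-bromosuccinimide, O=C1CCC(=O)N1Br
Why: SN2' bromination of the Baylis–Hillman alcohol through its alkoxysulfonium salt gives the thermodynamically preferred (Z)-2-(bromomethyl)enoate (C8 trans to the ester) from both C7 epimers under neutral conditions that spare enal, acetate and silyl ether.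

Step 10
Reactants: 18 methyl (2Z,4S,6E,10E)-10-(acetoxymethyl)-2-(bromomethyl)-6-methyl-12-oxo-4-(triethylsilyloxy)dodeca-2,6,10-trienoate
Product: 20 8-O-triethylsilyl-15-acetoxy-8-hydroxygermacra-1(10),4,11(13)-trien-12,6-olide (cis-fused), via hydroxy ester 19 (not isolated)
Conditions: In powder (3 equiv), THF–H2O 4:1, 0.002 M (syringe-pump addition of 18 over 10 h), 25 °C; then PPTS (20 mol %), CH2Cl2, 25 °C
Reagents that add atoms: none
Why: Intramolecular Barbier allylation (precedented for germacranolide ring closure): the (Z)-allylindium reacts through a chair transition state with the C8 chain axial to give the syn adduct (cis-lactone after PPTS lactonisation) and attacks C7 anti to the non-chelating OSiEt3 group with H-8 eclipsing the olefin, which sets C6 and C7 from C8; the ring-cis 4,5-olefin favours closure of the ten-membered ring.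

Step 11
Reactants: 20 8-O-triethylsilyl-15-acetoxy-8-hydroxygermacra-1(10),4,11(13)-trien-12,6-olide
Product: 21 15-acetoxy-8-hydroxygermacra-1(10),4,11(13)-trien-12,6-olide
Conditions: HF·pyridine, pyridine, THF, 0 °C
Reagents that add atoms: none
Why: Buffered HF·pyridine cleaves the secondary silyl ether without touching the acetate or lactone and without base that could shift the lactone to O8.

Step 12
Reactants: 22 methyl (R)-2-(2,2-dimethyl-1,3-dioxolan-4-yl)acetate
Product: 25 methyl (R)-2-(2,2-dimethyl-1,3-dioxolan-4-yl)acrylate, via Mannich base 23 (not isolated), via ammonium iodide 24 (not isolated)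
Conditions: LiN(i-Pr)2, THF, −78 °C; CH2=NMe2+ I−, −78 → 0 °C; then MeI (excess), 25 °C; then DBU, 25 °C
Reagents that add atoms: Eschenmoser's salt (N,N-dimethylmethyleneiminium iodide), C=[N+](C)C.[I-]
Why: Ester-enolate Mannich reaction at −78 °C (β-alkoxide elimination is slow at this temperature), quaternisation and E1cB loss of trimethylamine give the α-methylene ester; the dioxolane stereocentre is not involved.

Step 13
Reactants: 25 methyl (R)-2-(2,2-dimethyl-1,3-dioxolan-4-yl)acrylate
Product: 26 (R)-2-(2,2-dimethyl-1,3-dioxolan-4-yl)acrylic acid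
Conditions: LiOH, THF–H2O, 0 → 25 °C; then dilute HCl to pH 4, 0 °C
Reagents that add atoms: lithium hydroxide, [Li+].[OH-]
Why: Saponification by acyl–oxygen cleavage; the stereocentre carries no acidic hydrogen and the acetonide survives the brief cold acidification.

Step 14
Reactants: 21 15-acetoxy-8-hydroxygermacra-1(10),4,11(13)-trien-12,6-olide; 26 (R)-2-(2,2-dimethyl-1,3-dioxolan-4-yl)acrylic acid
Product: 28 15-acetoxy-8-[(R)-2-(2,2-dimethyl-1,3-dioxolan-4-yl)acryloyloxy]germacra-1(10),4,11(13)-trien-12,6-olide, via mixed anhydride 27 (not isolated)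
Conditions: 26, 2,4,6-trichlorobenzoyl chloride, Et3N, toluene, 25 °C; then 21, DMAP, 25 °C
Reagents that add atoms: none
Why: Yamaguchi esterification acylates the hindered C8 alcohol with the α-substituted acrylic acid through the mixed anhydride and acylpyridinium, with retention at C8 and C3'.

Step 15
Reactants: 28 15-acetoxy-8-[(R)-2-(2,2-dimethyl-1,3-dioxolan-4-yl)acryloyloxy]germacra-1(10),4,11(13)-trien-12,6-olide
Product: 29 15-acetoxy-8-[(R)-3,4-dihydroxy-2-methylidenebutanoyloxy]germacra-1(10),4,11(13)-trien-12,6-olide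
Conditions: AcOH–H2O 4:1, 30 °C
Reagents that add atoms: none
Why: Aqueous acetic acid hydrolyses the isopropylidene acetal while the acidic medium suppresses lactonisation of the freed 4'-OH onto the side-chain ester and leaves the allylic acetate and α-methylene lactone intact.

Step 16
Reactants: 29 15-acetoxy-8-[(R)-3,4-dihydroxy-2-methylidenebutanoyloxy]germacra-1(10),4,11(13)-trien-12,6-olide
Product: 30 CNP0307408.1 (1-hydroperoxy-10(14)-ene)
Conditions: O2, tetraphenylporphyrin (1 mol %), white LED, CH2Cl2, −10 °C, stop at one equivalent of O2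
Reagents that add atoms: dioxygen, O=O
Why: Schenck ene reaction: singlet oxygen selects the electron-rich 1(10) olefin (the 4,5-olefin carries two allylic oxygens and the enoates are electron-poor), abstracts hydrogen from C14 on the disubstituted side (cis effect) and adds to the outer face on the side of the C7–C11 bond, as in costunolide → peroxycostunolide, which forms the C1–O bond and sets C1.

**Compound list**
1 | (R)-glycidol | OC[C@@H]1CO1 | starting material
2 | lithium acetylide–ethylenediamine complex | [Li+].[C-]#C.NCCN | starting material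
3 | (S)-pent-4-yne-1,2-diol | C#CC[C@H](O)CO | intermediate
4 | (S)-4,5-bis(triethylsilyloxy)pent-1-yne | C#CC[C@H](O[Si](CC)(CC)CC)CO[Si](CC)(CC)CC | intermediate
5 | dimethyl[(S,E)-2-methyl-4,5-bis(triethylsilyloxy)pent-1-enyl]alane (Al cis to methyl) | C[Al](C)/C=C(\C)C[C@H](O[Si](CC)(CC)CC)CO[Si](CC)(CC)CC | intermediate
6 | (S,E)-3-methyl-5,6-bis(triethylsilyloxy)hex-2-en-1-ol | OC/C=C(\C)C[C@H](O[Si](CC)(CC)CC)CO[Si](CC)(CC)CC | intermediate
7 | methanesulfonate of 6 | CS(=O)(=O)OC/C=C(\C)C[C@H](O[Si](CC)(CC)CC)CO[Si](CC)(CC)CC | intermediate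
8 | (S,E)-1-bromo-3-methyl-5,6-bis(triethylsilyloxy)hex-2-ene | BrC/C=C(\C)C[C@H](O[Si](CC)(CC)CC)CO[Si](CC)(CC)CC | intermediate
9 | isoprene | C=CC(C)=C | starting material
10 | potassium 2-methylidenebut-3-en-1-ide | [K+].[CH2-]C(=C)C=C | intermediate
11 | (S,E)-4-methyl-8-methylidene-1,2-bis(triethylsilyloxy)deca-4,9-diene | C=CC(=C)CC/C=C(\C)C[C@H](O[Si](CC)(CC)CC)CO[Si](CC)(CC)CC | intermediate
12 | (S,E)-4-methyl-8-methylidene-2-(triethylsilyloxy)deca-4,9-dienal | C=CC(=C)CC/C=C(\C)C[C@H](O[Si](CC)(CC)CC)C=O | intermediate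
13 | methyl propiolate | C#CC(=O)OC | starting material
14 | [1-(methoxycarbonyl)ethenyl]diisobutylalane | C=C(C(=O)OC)[Al](CC(C)C)CC(C)C | intermediate
15 | methyl (4S,6E)-3-hydroxy-6-methyl-2,10-dimethylidene-4-(triethylsilyloxy)dodeca-6,11-dienoate (both C3 epimers) | C=CC(=C)CC/C=C(\C)C[C@H](O[Si](CC)(CC)CC)C(O)C(=C)C(=O)OC | intermediate
16 | methyl (4S,6E,10E)-10-(acetoxymethyl)-3,12-dihydroxy-6-methyl-2-methylidene-4-(triethylsilyloxy)dodeca-6,10-dienoate (CH2OH cis to the chain, trans to CH2OAc) | OC/C=C(/COC(C)=O)CC/C=C(\C)C[C@H](O[Si](CC)(CC)CC)C(O)C(=C)C(=O)OC | intermediate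
17 | methyl (4S,6E,10E)-10-(acetoxymethyl)-3-hydroxy-6-methyl-2-methylidene-12-oxo-4-(triethylsilyloxy)dodeca-6,10-dienoate | O=C/C=C(/COC(C)=O)CC/C=C(\C)C[C@H](O[Si](CC)(CC)CC)C(O)C(=C)C(=O)OC | intermediate
18 | methyl (2Z,4S,6E,10E)-10-(acetoxymethyl)-2-(bromomethyl)-6-methyl-12-oxo-4-(triethylsilyloxy)dodeca-2,6,10-trienoate | O=C/C=C(/COC(C)=O)CC/C=C(\C)C[C@H](O[Si](CC)(CC)CC)/C=C(\CBr)C(=O)OC | intermediate
19 | ten-membered hydroxy ester: methyl 2-[15-acetoxy-6-hydroxy-8-(triethylsilyloxy)germacra-1(10),4-dien-7-yl]acrylate; 1(10)E, C3/C6 cis at C4=C5; C6, C7, C8 arranged as in the target | COC(=O)C(=C)[C@H]1[C@@H](O)/C=C(/COC(C)=O)CC/C=C(\C)C[C@@H]1O[Si](CC)(CC)CC | intermediate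
20 | 8-O-triethylsilyl-15-acetoxy-8-hydroxygermacra-1(10),4,11(13)-trien-12,6-olide; cis-fused lactone (H-6/H-7 cis, H-7/H-8 trans), 1(10)E, C3/C6 cis at C4=C5 | C=C1C(=O)O[C@H]2/C=C(/COC(C)=O)CC/C=C(\C)C[C@H](O[Si](CC)(CC)CC)[C@@H]12 | intermediate
21 | (6S,7R,8S)-15-acetoxy-8-hydroxygermacra-1(10),4,11(13)-trien-12,6-olide; geometry as in 20 | C=C1C(=O)O[C@H]2/C=C(/COC(C)=O)CC/C=C(\C)C[C@H](O)[C@@H]12 | intermediate
22 | methyl (R)-2-(2,2-dimethyl-1,3-dioxolan-4-yl)acetate | COC(=O)C[C@@H]1COC(C)(C)O1 | starting material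
23 | methyl 3-(dimethylamino)-2-[(R)-2,2-dimethyl-1,3-dioxolan-4-yl]propanoate (C2 epimers) | COC(=O)C(CN(C)C)[C@@H]1COC(C)(C)O1 | intermediate
24 | trimethylammonium iodide of 23 | COC(=O)C(C[N+](C)(C)C)[C@@H]1COC(C)(C)O1.[I-] | intermediate
25 | methyl (R)-2-(2,2-dimethyl-1,3-dioxolan-4-yl)acrylate | COC(=O)C(=C)[C@@H]1COC(C)(C)O1 | intermediate
26 | (R)-2-(2,2-dimethyl-1,3-dioxolan-4-yl)acrylic acid | OC(=O)C(=C)[C@@H]1COC(C)(C)O1 | intermediate
27 | mixed anhydride of 26 with 2,4,6-trichlorobenzoic acid | O=C(OC(=O)C(=C)[C@@H]1COC(C)(C)O1)c1c(Cl)cc(Cl)cc1Cl | intermediate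
28 | 8-O-[(R)-2-(2,2-dimethyl-1,3-dioxolan-4-yl)acryloyl] ester of 21 | C=C1C(=O)O[C@H]2/C=C(/COC(C)=O)CC/C=C(\C)C[C@H](OC(=O)C(=C)[C@@H]3COC(C)(C)O3)[C@@H]12 | intermediate
29 | 8-O-[(R)-3,4-dihydroxy-2-methylidenebutanoyl] ester of 21 (1(10)-olefin precursor) | C=C1C(=O)O[C@H]2/C=C(/COC(C)=O)CC/C=C(\C)C[C@H](OC(=O)C(=C)[C@@H](O)CO)[C@@H]12 | intermediate
30 | CNP0307408.1: (1R,6S,7R,8S,3'R) 1-hydroperoxy-10(14)-ene | C=C1C(=O)O[C@H]2/C=C(/COC(C)=O)CC[C@@H](OO)C(=C)C[C@H](OC(=O)C(=C)[C@@H](O)CO)[C@@H]12 | target

**Step count and risks**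

Total: 16 steps. Longest linear sequence: 14 steps (steps 1–11, then 14–16); steps 12–13 make the side-chain acid in parallel.

The three steps most likely to fail:

Step 8 (the proposed new reaction). Likely failures are acetate rather than water attacking first (giving the diacetate or the regioisomeric hydroxy acetate), double hydration, Wacker-type enal formation with C15 left as methyl, and an E/Z mixture at C4=C5. The fallback uses known chemistry and sets out from 15. Bäckvall 1,4-diacetoxylation (Pd(OAc)2 5 mol %, LiOAc, catalytic benzoquinone, MnO2, AcOH–acetone, 25 °C) gives methyl (4S,6E,10E)-12-acetoxy-10-(acetoxymethyl)-3-hydroxy-6-methyl-2-methylidene-4-(triethylsilyloxy)dodeca-6,10-dienoate F1. A lipase (Candida antarctica lipase B, pH 7 phosphate buffer–acetone) then hydrolyses the less hindered C6 acetate regioselectively. This returns to the route at 16, here isolated, which is oxidised to 17 with TEMPO/PhI(OAc)2 as in step 8.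

Step 10 (macrocyclisation). Risks are oligomerisation or protodebromination, and the wrong relative configuration at C6/C7 if ring strain overrides the acyclic preference. The fallback sets out from 18 and replaces the in-situ organoindium by an isolable allylboronate. Borylation with B2pin2 catalysed by Pd2(dba)3 (THF, 40 °C, no base) gives the pinacol allylboronate methyl (2E,4S,6E,10E)-10-(acetoxymethyl)-6-methyl-12-oxo-2-[(4,4,5,5-tetramethyl-1,3,2-dioxaborolan-2-yl)methyl]-4-(triethylsilyloxy)dodeca-2,6,10-trienoate F2. It is stable at room temperature because 2-alkoxycarbonyl allylboronates add to aldehydes only on heating. Thermolysis at high dilution (toluene, 0.002 M, 90 °C) closes the ring through a closed six-membered transition state, in which the boronate geometry dictates the syn adduct. Work-up and PPTS give the lactone, returning to the route at 20.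

Step 16 (ene reaction). Risks are hydrogen abstraction from C2 or C9, attack on the wrong face at C1, and over-oxidation of the polar diol substrate. The fallback sets out from 28 and forms the C1–O bond before the diol is unmasked. Photo-oxygenation of 28 (O2, tetraphenylporphyrin, light, CH2Cl2, −10 °C) gives the hydroperoxy acetonide F3, whose regio- and C1-isomers are separated at this non-polar stage. AcOH–H2O 4:1 at 25 °C then removes the acetonide (allylic hydroperoxides tolerate these conditions) and returns to the route at 30.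

**Further compounds**
F1 | step 8 | methyl (4S,6E,10E)-12-acetoxy-10-(acetoxymethyl)-3-hydroxy-6-methyl-2-methylidene-4-(triethylsilyloxy)dodeca-6,10-dienoate | CC(=O)OC/C=C(/COC(C)=O)CC/C=C(\C)C[C@H](O[Si](CC)(CC)CC)C(O)C(=C)C(=O)OC
F2 | step 10 | methyl (2E,4S,6E,10E)-10-(acetoxymethyl)-6-methyl-12-oxo-2-[(4,4,5,5-tetramethyl-1,3,2-dioxaborolan-2-yl)methyl]-4-(triethylsilyloxy)dodeca-2,6,10-trienoate | O=C/C=C(/COC(C)=O)CC/C=C(\C)C[C@H](O[Si](CC)(CC)CC)/C=C(\CB1OC(C)(C)C(C)(C)O1)C(=O)OC
F3 | step 16 | 1-hydroperoxy-10(14)-ene derived from 28 (acetonide of 30) | C=C1C(=O)O[C@H]2/C=C(/COC(C)=O)CC[C@@H](OO)C(=C)C[C@H](OC(=O)C(=C)[C@@H]3COC(C)(C)O3)[C@@H]12
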